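Readings and results were generated by integration with constants of no real substance; scatter was added.

Monday's flask stands still at 55% of its starting material at 5.00 min, higher than Tuesday's 3% at the same time, and the two differ in the reagent charged, 0.35 equiv against 1.4 equiv. I have to decide whether 0.700 equiv is a charge worth making, and whether 6.0 min is long enough to read it.

| setting | Monday's | Tuesday's | flask |
|---|---|---|---|
| starting material | 0.50 M | 0.50 M | 0.50 M |
| reagent | 0.35 equiv (fed, over 80 s) | 1.4 equiv (fed, over 80 s) | 0.700 equiv (fed, over 80 s) |
| remark | run made earlier | run made earlier |  |
| time |  |  | 6.0 min |

| run | time / min | starting material / % | target / % |
|---|---|---|---|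
| Monday's | 1.33 | 71 | 10 |
| Monday's | 2.50 | 61 | 10 |
| Monday's | 4.00 | 55 | 12 |
| Monday's | 5.00 | 55 | 11 |
| Tuesday's | 0.417 | 80 | 8 |
| Tuesday's | 0.833 | 52 | 20 |
| Tuesday's | 2.00 | 5 | 35 |
| Tuesday's | 5.00 | 3 | 35 |

(each reading ± 1.5 percentage points)

- why nothing more happens at 6.0 min, or that something still does (forward and back rates have come level / it is still moving / the reagent has run out first / all of the starting material has reacted)
- how much of the starting material has reacted by 6.0 min
- how much target there is at 6.0 min, in percent of the starting material charged
- how much side product B there is at 6.0 min, in percent of the starting material charged
- how much isomer of the product there is at 6.0 min, in percent of the starting material charged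
- amount of target if the flask were left three thousand times as long, in percent of the starting material charged

- percent here means starting material units held: one side product B counts as two
- the reaction counts as stopped when no species that holds the starting material changes by six tenths of a point or more over the second half of the time

I solve the two ends first, then join them. At the lean end, Monday's flask lost 45.0% of its starting material on 0.35 equiv of reagent and then stopped, which gives s = 1.29, the consumption ratio: starting material lost per reagent charged, in a flask where the reagent is the limiting reagent. At the rich end, Tuesday's flask shows that a surplus of reagent takes the starting material down to 3%.

Between them, if Monday's s carries over, s times the new flask's charge reckons an end point of 90.0% reacted, an estimate and not a bound, which is short of complete conversion, so I expect reagent to be limiting here too. The time is a separate matter. Monday's flask took from the end of its feed at 80 s until about 4.00 min to stand still, and its last reagent met 55% of starting material. The last reagent in the new flask meets about 10.0%, which is less, so I scale the tail to some 14.7 min after the feed. I therefore charge 0.700 equiv and read at 6.0 min, expecting a flask that is still moving and stands some way below that end point.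

The forecast says it is still moving, with 80% reacted, 26% target, 22% side product B, 32% isomer of the product and 29% target in the long run, on these grounds: “The tail then slows as both deplete”.

The flask gives it is still moving, with 81.0% reacted, 25.1% target, 30.0% side product B, 14.1% isomer of the product and 29.4% target in the long run.

    starting material + reagent ⇌ intermediate A (K = 0.520 /M, k = 0.0120 /M/s)
    starting material + reagent ⇌ intermediate B (K = 21.0 /M, k = 0.0500 /M/s)
    starting material + reagent → target (k = 0.0510 /M/s)
    reagent + intermediate A → side product A (k = 0.0130 /M/s)
    starting material + intermediate B → side product B (k = 0.0180 /M/s)
    target ⇌ isomer of the product (K = 0.620, k = 0.00520 /s)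

Monday's s reckoned 90.0% reacted for this flask. The flask has 81.0% reacted at 6.0 min and 91.3% at 60.0 min, a little past the reckoning, when 0.0587% of its reagent is left. The neighbouring flask has 0.280 equiv of reagent, with the other charges and the time unchanged. There s reckons 36.1% reacted, and that flask has 37.7% reacted at 6.0 min, again past the reckoning, with 0.697% of its reagent left.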